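The 14-membered carbocycle is opened at C12–C13, the bond between the β-carbon of the C11 enoate and a plain methylene that lies far from C3, C5, C6 and C10. A nickel-catalysed reductive coupling of two electrophilic carbons, the (Z)-β-iodo enoate at C12 and a primary iodide at C13, closes this ring in one operation, so no organometallic reagent has to coexist with two enoates. The seco diiodide carries the C5–C8 (E,E)-diene and silyl ethers at C3 and C10 in place of the vinyl epoxide and the acetates. It is assembled by Suzuki coupling (C6–C7), Still–Gennari olefination (C1=C2) and a catalytic asymmetric iodo-aldol reaction (C10–C11).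

Key step: step 17

Remark: ring atoms are numbered C1(CO2Me)=C2, C3(OAc), C4, C5(Me), C6, C7=C8(iPr), C9, C10(OAc), C11(CO2Me)=C12, C13, C14, and open-chain intermediates are discussed with the same numbers; the target is 3R,5S,6S,10R with 1Z,7E,11Z alkenes.
Assumption: the oxazaborolidinium catalyst of step 13 is whichever enantiomer exposes the Si face of an aliphatic aldehyde held by formyl C–H···O binding.

Step 1
Reactants: 1 (R)-glycidyl 4-methoxybenzyl ether; 2 lithium acetylide–ethylenediamine complex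
Product: 3 (2R)-1-[(4-methoxybenzyl)oxy]pent-4-yn-2-ol
Conditions: LiC≡CH·H2NCH2CH2NH2 (1.5 equiv), DMSO, 0 °C to rt; H2O quench
Reagents that add atoms: none
Why: SN2 opening of the terminal epoxide by the acetylide at its unsubstituted carbon (epoxide alkynylation) leaves the existing stereocentre untouched, so the R carbinol that becomes C3 is carried over from 1.

Step 2
Reactants: 3 (2R)-1-[(4-methoxybenzyl)oxy]pent-4-yn-2-ol
Product: 4 tert-butyl{[(2R)-1-[(4-methoxybenzyl)oxy]pent-4-yn-2-yl]oxy}dimethylsilane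
Conditions: t-BuMe2SiCl, imidazole, DMF, rt
Reagents that add atoms: tert-butyldimethylsilyl chloride, CC(C)(C)[Si](C)(C)Cl
Why: Imidazole-promoted silylation of the secondary alcohol installs the C3 silyl ether, which has to last until after ring closure.

Step 3
Reactants: 4 tert-butyl{[(2R)-1-[(4-methoxybenzyl)oxy]pent-4-yn-2-yl]oxy}dimethylsilane
Product: 6 tert-butyl{[(2R,4E)-5-iodo-1-[(4-methoxybenzyl)oxy]-4-methylpent-4-en-2-yl]oxy}dimethylsilane, via alkenyldimethylalane 5 (not isolated)
Conditions: AlMe3 (2.5 equiv), (C5H5)2ZrCl2 (0.25 equiv), CH2Cl2, 0 °C to rt; then I2, THF, −30 °C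
Reagents that add atoms: trimethylaluminium, C[Al](C)C; iodine, II
Why: Zirconium-catalysed carboalumination (Negishi carboalumination) adds methyl and aluminium syn across the terminal alkyne with methyl on the internal carbon, and iodinolysis of the C–Al bond with retention gives the E alkenyl iodide (C4 trans to I), which fixes the C5=C6 geometry.

Step 4
Reactants: 6 tert-butyl{[(2R,4E)-5-iodo-1-[(4-methoxybenzyl)oxy]-4-methylpent-4-en-2-yl]oxy}dimethylsilane
Product: 7 (2R,4E)-2-[(tert-butyldimethylsilyl)oxy]-5-iodo-4-methylpent-4-en-1-ol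
Conditions: DDQ, CH2Cl2/pH 7 phosphate buffer, 0 °C to rt
Reagents that add atoms: none
Why: Oxidative cleavage of the 4-methoxybenzyl ether by DDQ (electron transfer to the benzylic oxocarbenium ion, then hydrolysis) frees only the C2 hydroxyl, and it is placed here, before the easily oxidised diene exists.

Step 5
Reactants: 7 (2R,4E)-2-[(tert-butyldimethylsilyl)oxy]-5-iodo-4-methylpent-4-en-1-ol
Product: 8 (2R,4E)-2-[(tert-butyldimethylsilyl)oxy]-5-iodo-4-methylpent-4-enal
Conditions: Dess–Martin periodinane, NaHCO3, CH2Cl2, 0 °C to rt; used crude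
Reagents that add atoms: none
Why: Dess–Martin oxidation under bicarbonate buffering gives the α-silyloxy aldehyde without epimerising C3, and the crude aldehyde is taken directly into the olefination.

Step 6
Reactants: 9 methyl bis(2,2,2-trifluoroethyl)phosphonoacetate; 10 tert-butyl(2-iodoethoxy)dimethylsilane
Product: 11 methyl 2-[bis(2,2,2-trifluoroethoxy)phosphoryl]-4-[(tert-butyldimethylsilyl)oxy]butanoate
Conditions: NaH, DMF, 0 °C; then 10, 50 °C
Reagents that add atoms: none
Why: C-alkylation of the sodium phosphonoacetate by the primary iodide (SN2) attaches the C13–C14 arm as a silyl ether, because an α-(2-iodoethyl)phosphonate anion would close to a cyclopropane instead of olefinating.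

Step 7
Reactants: 8 (2R,4E)-2-[(tert-butyldimethylsilyl)oxy]-5-iodo-4-methylpent-4-enal; 11 methyl 2-[bis(2,2,2-trifluoroethoxy)phosphoryl]-4-[(tert-butyldimethylsilyl)oxy]butanoate
Product: 12 methyl (2Z,4R,6E)-4-[(tert-butyldimethylsilyl)oxy]-2-{2-[(tert-butyldimethylsilyl)oxy]ethyl}-7-iodo-6-methylhepta-2,6-dienoate
Conditions: KN(SiMe3)2, 18-crown-6, THF, −78 °C
Reagents that add atoms: none
Why: Still–Gennari olefination: the electron-poor trifluoroethyl phosphonate eliminates from the kinetic adduct faster than it equilibrates, which gives the Z trisubstituted enoate (ester cis to C3) and sets the C1=C2 geometry.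

Step 8
Reactants: 13 3-methylbut-1-yne
Product: 15 2-[(1Z)-2-bromo-3-methylbut-1-en-1-yl]-4,4,5,5-tetramethyl-1,3,2-dioxaborolane, via dibromoborane 14 (not isolated)
Conditions: BBr3, CH2Cl2, −78 °C to rt; then pinacol, CH2Cl2, 0 °C to rt
Reagents that add atoms: boron tribromide, BrB(Br)Br; pinacol, CC(C)(O)C(C)(C)O
Why: Bromoboration of the terminal alkyne is a syn addition that places boron on the terminal carbon (Br cis to B), and esterification with pinacol gives a configurationally stable alkenylboronate with isopropyl trans to boron.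

Step 9
Reactants: 15 2-[(1Z)-2-bromo-3-methylbut-1-en-1-yl]-4,4,5,5-tetramethyl-1,3,2-dioxaborolane; 16 (2-ethoxy-2-oxoethyl)zinc bromide
Product: 17 ethyl (3E)-4-methyl-3-[(4,4,5,5-tetramethyl-1,3,2-dioxaborolan-2-yl)methylidene]pentanoate
Conditions: Pd[P(t-Bu)3]2 (3 mol%), THF, 25 °C
Reagents that add atoms: none
Why: Negishi coupling of the alkenyl bromide with the Reformatsky reagent proceeds with retention at the alkene and leaves the boronate alone (no base for boron transmetalation), so the C9 carbon ends cis to boron.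

Step 10
Reactants: 17 ethyl (3E)-4-methyl-3-[(4,4,5,5-tetramethyl-1,3,2-dioxaborolan-2-yl)methylidene]pentanoate
Product: 18 (3E)-4-methyl-3-[(4,4,5,5-tetramethyl-1,3,2-dioxaborolan-2-yl)methylidene]pentan-1-ol
Conditions: i-Bu2AlH (2.2 equiv), CH2Cl2, −78 °C; aq. potassium sodium tartrate
Reagents that add atoms: none
Why: Hydride reduction of the ester to the primary alcohol at low temperature spares the pinacol boronate and delivers C10 at the alcohol level, so that the isomerisation-prone aldehyde is made only when it is needed.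

Step 11
Reactants: 12 methyl (2Z,4R,6E)-4-[(tert-butyldimethylsilyl)oxy]-2-{2-[(tert-butyldimethylsilyl)oxy]ethyl}-7-iodo-6-methylhepta-2,6-dienoate; 18 (3E)-4-methyl-3-[(4,4,5,5-tetramethyl-1,3,2-dioxaborolan-2-yl)methylidene]pentan-1-ol
Product: 19 methyl (2Z,4R,6E,8E)-4-[(tert-butyldimethylsilyl)oxy]-2-{2-[(tert-butyldimethylsilyl)oxy]ethyl}-11-hydroxy-6-methyl-9-(propan-2-yl)undeca-2,6,8-trienoate
Conditions: PdCl2[1,1'-bis(diphenylphosphino)ferrocene] (5 mol%), K3PO4, THF/H2O, rt to 40 °C
Reagents that add atoms: none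
Why: Suzuki–Miyaura coupling forms C6–C7 with retention at both alkenyl carbons (insertion of zerovalent palladium into C–I, base-assisted transmetalation, reductive elimination), so the 5E,7E diene is assembled from two geometrically defined halves.

Step 12
Reactants: 19 methyl (2Z,4R,6E,8E)-4-[(tert-butyldimethylsilyl)oxy]-2-{2-[(tert-butyldimethylsilyl)oxy]ethyl}-11-hydroxy-6-methyl-9-(propan-2-yl)undeca-2,6,8-trienoate
Product: 20 methyl (2Z,4R,6E,8E)-4-[(tert-butyldimethylsilyl)oxy]-2-{2-[(tert-butyldimethylsilyl)oxy]ethyl}-6-methyl-11-oxo-9-(propan-2-yl)undeca-2,6,8-trienoate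
Conditions: Dess–Martin periodinane, NaHCO3, CH2Cl2, 0 °C; used crude at once
Reagents that add atoms: none
Why: Buffered Dess–Martin oxidation of the only free hydroxyl gives the C10 aldehyde under neutral conditions, which limits migration of the C7=C8 bond into conjugation.

Step 13
Reactants: 20 methyl (2Z,4R,6E,8E)-4-[(tert-butyldimethylsilyl)oxy]-2-{2-[(tert-butyldimethylsilyl)oxy]ethyl}-6-methyl-11-oxo-9-(propan-2-yl)undeca-2,6,8-trienoate; 21 methyl propiolate
Product: 24 dimethyl (2Z,4R,6E,8E,11R,12Z)-4-[(tert-butyldimethylsilyl)oxy]-2-{2-[(tert-butyldimethylsilyl)oxy]ethyl}-11-hydroxy-12-(iodomethylidene)-6-methyl-9-(propan-2-yl)trideca-2,6,8-trienedioate, via silyl allenolate 22 (not isolated), via C10 trimethylsilyl ether 23 (not isolated)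
Conditions: Me3SiI (1.3 equiv), 3,3-diphenyl-1-(2-methylphenyl)tetrahydro-1H,3H-pyrrolo[1,2-c][1,3,2]oxazaborole·HN(SO2CF3)2 (20 mol%, enantiomer chosen for the R configuration at C10), EtCN, −78 °C; then citric acid, MeOH, 0 °C
Reagents that add atoms: iodotrimethylsilane, C[Si](C)(C)I
Why: Iodide adds to the propiolate to give silyl allenolate 22, which undergoes a Mukaiyama-type aldol addition to the aldehyde bound to the chiral boron cation (catalytic asymmetric β-iodo Morita–Baylis–Hillman coupling); attack on the Si face sets C10 as R, approach anti to iodine gives the Z β-iodo enoate (I cis to CO2Me), and the non-basic −78 °C medium keeps the skipped dienal intact.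

Step 14
Reactants: 24 dimethyl (2Z,4R,6E,8E,11R,12Z)-4-[(tert-butyldimethylsilyl)oxy]-2-{2-[(tert-butyldimethylsilyl)oxy]ethyl}-11-hydroxy-12-(iodomethylidene)-6-methyl-9-(propan-2-yl)trideca-2,6,8-trienedioate
Product: 25 dimethyl (2Z,4R,6E,8E,11R,12Z)-4,11-bis[(tert-butyldimethylsilyl)oxy]-2-{2-[(tert-butyldimethylsilyl)oxy]ethyl}-12-(iodomethylidene)-6-methyl-9-(propan-2-yl)trideca-2,6,8-trienedioate
Conditions: t-BuMe2SiOSO2CF3, 2,6-lutidine, CH2Cl2, −78 to 0 °C
Reagents that add atoms: tert-butyldimethylsilyl triflate, CC(C)(C)[Si](C)(C)OS(=O)(=O)C(F)(F)F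
Why: Silylation with the silyl triflate and a hindered base caps the hindered C10 carbinol without touching the β-iodo enoate, so that no ionisable allylic oxygen is offered to nickel later.

Step 15
Reactants: 25 dimethyl (2Z,4R,6E,8E,11R,12Z)-4,11-bis[(tert-butyldimethylsilyl)oxy]-2-{2-[(tert-butyldimethylsilyl)oxy]ethyl}-12-(iodomethylidene)-6-methyl-9-(propan-2-yl)trideca-2,6,8-trienedioate
Product: 26 dimethyl (2Z,4R,6E,8E,11R,12Z)-4,11-bis[(tert-butyldimethylsilyl)oxy]-2-(2-hydroxyethyl)-12-(iodomethylidene)-6-methyl-9-(propan-2-yl)trideca-2,6,8-trienedioate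
Conditions: HF·pyridine, pyridine, THF, 0 °C
Reagents that add atoms: none
Why: Buffered fluoride desilylation discriminates on steric grounds, cleaving the primary silyl ether while the two secondary ones persist, and the cold, weakly acidic medium should keep the γ-hydroxy ester from lactonising.

Step 16
Reactants: 26 dimethyl (2Z,4R,6E,8E,11R,12Z)-4,11-bis[(tert-butyldimethylsilyl)oxy]-2-(2-hydroxyethyl)-12-(iodomethylidene)-6-methyl-9-(propan-2-yl)trideca-2,6,8-trienedioate
Product: 27 dimethyl (2Z,4R,6E,8E,11R,12Z)-4,11-bis[(tert-butyldimethylsilyl)oxy]-2-(2-iodoethyl)-12-(iodomethylidene)-6-methyl-9-(propan-2-yl)trideca-2,6,8-trienedioate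
Conditions: PPh3, I2, imidazole (premixed), CH2Cl2, 0 °C
Reagents that add atoms: iodine, II
Why: Appel iodination converts the primary alcohol through its alkoxyphosphonium salt into the C13 iodide by SN2, and premixing phosphine and iodine keeps free iodine away from the diene.

Step 17
Reactants: 27 dimethyl (2Z,4R,6E,8E,11R,12Z)-4,11-bis[(tert-butyldimethylsilyl)oxy]-2-(2-iodoethyl)-12-(iodomethylidene)-6-methyl-9-(propan-2-yl)trideca-2,6,8-trienedioate
Product: 28 dimethyl (1Z,3R,5E,7E,10R,11Z)-3,10-bis[(tert-butyldimethylsilyl)oxy]-5-methyl-8-(propan-2-yl)cyclotetradeca-1,5,7,11-tetraene-1,11-dicarboxylate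
Conditions: NiBr2(MeOCH2CH2OMe) (0.5 equiv), 4,4'-di-tert-butyl-2,2'-bipyridine (0.6 equiv), Zn dust (6 equiv), NaI (1 equiv), DMA, 25 °C; 27 added by syringe pump over 12 h, final 2 mM
Reagents that add atoms: none
Why: Zerovalent nickel (from NiBr2 and Zn, carried by the bipyridine) inserts into the C12–I bond with retention, a monovalent nickel species abstracts iodine from C13, and the primary radical is captured by the divalent alkenylnickel to give a trivalent alkyl(alkenyl)nickel that forms C12–C13 by reductive elimination while Zn returns nickel to its low-valent state. The closest known reaction type is the nickel-catalysed reductive cross-electrophile coupling of alkenyl halides with alkyl halides, run here within one molecule. The 14-membered ring closes head to tail through a 15-membered nickelacycle, so no exo/endo choice arises, and no stereocentre is formed. Ring closure has to outrun oligomerisation: slow addition to 2 mM keeps the seco compound scarce, and three rigid alkene units (two trisubstituted enoates and the E,E-diene) leave few rotors in the chain. The C11=C12 geometry has to survive: nickel at C12 lies cis to the C11 ester, so carbonyl chelation holds the Z arrangement even if an allenolate pathway is open, and hetero-coupling is intrinsic because the sp2 iodide reacts by two-electron insertion and the sp3 iodide by halogen abstraction. Silyl ethers at C3 and C10 and a diene in place of the vinyl epoxide give nickel no ionisable allylic leaving group.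

Step 18
Reactants: 28 dimethyl (1Z,3R,5E,7E,10R,11Z)-3,10-bis[(tert-butyldimethylsilyl)oxy]-5-methyl-8-(propan-2-yl)cyclotetradeca-1,5,7,11-tetraene-1,11-dicarboxylate
Product: 30 dimethyl (1Z,3R,5E,7E,10R,11Z)-3,10-diacetoxy-5-methyl-8-(propan-2-yl)cyclotetradeca-1,5,7,11-tetraene-1,11-dicarboxylate, via macrocyclic diol 29 (not isolated)
Conditions: HF·pyridine, pyridine, THF, 0 °C to rt; aq. NaHCO3, extraction, concentration below 20 °C; then Ac2O, 4-(dimethylamino)pyridine, pyridine, CH2Cl2, 0 °C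
Reagents that add atoms: acetic anhydride, CC(=O)OC(C)=O
Why: Buffered fluoride desilylation followed at once by nucleophile-catalysed acetylation of the crude diol exchanges both silyl ethers for acetates without touching a stereocentre, and acetylating without purification gives the (Z)-γ-hydroxy enoate at C3 little time to close to a butenolide.

Step 19
Reactants: 30 dimethyl (1Z,3R,5E,7E,10R,11Z)-3,10-diacetoxy-5-methyl-8-(propan-2-yl)cyclotetradeca-1,5,7,11-tetraene-1,11-dicarboxylate
Product: 31 dimethyl (1Z,3R,5S,6S,7E,10R,11Z)-3,10-diacetoxy-5,6-epoxy-5-methyl-8-(propan-2-yl)cyclotetradeca-1,7,11-triene-1,11-dicarboxylate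
Conditions: 1,2:4,5-di-O-isopropylidene-β-L-erythro-2,3-hexodiulo-2,6-pyranose (1.0 equiv), KHSO5 (as 2KHSO5·KHSO4·K2SO4), NaHCO3, Bu4NHSO4, MeCN/H2O, 0 °C, pH about 8
Reagents that add atoms: potassium peroxymonosulfate, [K+].[O-]S(=O)(=O)OO
Why: Shi epoxidation: the chiral dioxirane from the L-configured ketone attacks the methyl-bearing C5=C6 bond of the diene through a spiro transition state (C7=C8 is shielded by isopropyl, both enoates are electron-poor, and the vinyl epoxide formed is deactivated), and it delivers oxygen to the face that gives 5S,6S, the mirror image of the sense established for the D-fructose-derived ketone on trans-trisubstituted alkenes.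

Compound list
1 | (R)-glycidyl 4-methoxybenzyl ether | COc1ccc(COC[C@H]2CO2)cc1 | starting material
2 | lithium acetylide–ethylenediamine complex | [Li]C#C.NCCN | starting material
3 | (2R)-1-[(4-methoxybenzyl)oxy]pent-4-yn-2-ol | COc1ccc(COC[C@H](O)CC#C)cc1 | intermediate
4 | tert-butyl{[(2R)-1-[(4-methoxybenzyl)oxy]pent-4-yn-2-yl]oxy}dimethylsilane | COc1ccc(COC[C@H](O[Si](C)(C)C(C)(C)C)CC#C)cc1 | intermediate
5 | dimethyl[(1E,4R)-4-[(tert-butyldimethylsilyl)oxy]-5-[(4-methoxybenzyl)oxy]-2-methylpent-1-en-1-yl]alumane | COc1ccc(COC[C@H](O[Si](C)(C)C(C)(C)C)C/C(C)=C/[Al](C)C)cc1 | intermediate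
6 | tert-butyl{[(2R,4E)-5-iodo-1-[(4-methoxybenzyl)oxy]-4-methylpent-4-en-2-yl]oxy}dimethylsilane | COc1ccc(COC[C@H](O[Si](C)(C)C(C)(C)C)C/C(C)=C/I)cc1 | intermediate
7 | (2R,4E)-2-[(tert-butyldimethylsilyl)oxy]-5-iodo-4-methylpent-4-en-1-ol | OC[C@H](O[Si](C)(C)C(C)(C)C)C/C(C)=C/I | intermediate
8 | (2R,4E)-2-[(tert-butyldimethylsilyl)oxy]-5-iodo-4-methylpent-4-enal | O=C[C@H](O[Si](C)(C)C(C)(C)C)C/C(C)=C/I | intermediate
9 | methyl bis(2,2,2-trifluoroethyl)phosphonoacetate | COC(=O)CP(=O)(OCC(F)(F)F)OCC(F)(F)F | starting material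
10 | tert-butyl(2-iodoethoxy)dimethylsilane | CC(C)(C)[Si](C)(C)OCCI | starting material
11 | methyl 2-[bis(2,2,2-trifluoroethoxy)phosphoryl]-4-[(tert-butyldimethylsilyl)oxy]butanoate (racemic) | COC(=O)C(CCO[Si](C)(C)C(C)(C)C)P(=O)(OCC(F)(F)F)OCC(F)(F)F | intermediate
12 | methyl (2Z,4R,6E)-4-[(tert-butyldimethylsilyl)oxy]-2-{2-[(tert-butyldimethylsilyl)oxy]ethyl}-7-iodo-6-methylhepta-2,6-dienoate | COC(=O)/C(CCO[Si](C)(C)C(C)(C)C)=C\[C@H](O[Si](C)(C)C(C)(C)C)C/C(C)=C/I | intermediate
13 | 3-methylbut-1-yne | CC(C)C#C | starting material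
14 | dibromo[(1Z)-2-bromo-3-methylbut-1-en-1-yl]borane | CC(C)/C(Br)=C/B(Br)Br | intermediate
15 | 2-[(1Z)-2-bromo-3-methylbut-1-en-1-yl]-4,4,5,5-tetramethyl-1,3,2-dioxaborolane | CC(C)/C(Br)=C/B1OC(C)(C)C(C)(C)O1 | intermediate
16 | (2-ethoxy-2-oxoethyl)zinc bromide | CCOC(=O)C[Zn]Br | starting material
17 | ethyl (3E)-4-methyl-3-[(4,4,5,5-tetramethyl-1,3,2-dioxaborolan-2-yl)methylidene]pentanoate | CCOC(=O)C/C(=C\B1OC(C)(C)C(C)(C)O1)C(C)C | intermediate
18 | (3E)-4-methyl-3-[(4,4,5,5-tetramethyl-1,3,2-dioxaborolan-2-yl)methylidene]pentan-1-ol | OCC/C(=C\B1OC(C)(C)C(C)(C)O1)C(C)C | intermediate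
19 | methyl (2Z,4R,6E,8E)-4-[(tert-butyldimethylsilyl)oxy]-2-{2-[(tert-butyldimethylsilyl)oxy]ethyl}-11-hydroxy-6-methyl-9-(propan-2-yl)undeca-2,6,8-trienoate | COC(=O)/C(CCO[Si](C)(C)C(C)(C)C)=C\[C@H](O[Si](C)(C)C(C)(C)C)C/C(C)=C/C=C(/C(C)C)CCO | intermediate
20 | methyl (2Z,4R,6E,8E)-4-[(tert-butyldimethylsilyl)oxy]-2-{2-[(tert-butyldimethylsilyl)oxy]ethyl}-6-methyl-11-oxo-9-(propan-2-yl)undeca-2,6,8-trienoate | COC(=O)/C(CCO[Si](C)(C)C(C)(C)C)=C\[C@H](O[Si](C)(C)C(C)(C)C)C/C(C)=C/C=C(/C(C)C)CC=O | intermediate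
21 | methyl propiolate | C#CC(=O)OC | starting material
22 | 1-iodo-3-methoxy-3-[(trimethylsilyl)oxy]propa-1,2-diene | COC(O[Si](C)(C)C)=C=CI | intermediate
23 | dimethyl (2Z,4R,6E,8E,11R,12Z)-4-[(tert-butyldimethylsilyl)oxy]-2-{2-[(tert-butyldimethylsilyl)oxy]ethyl}-12-(iodomethylidene)-6-methyl-9-(propan-2-yl)-11-[(trimethylsilyl)oxy]trideca-2,6,8-trienedioate | COC(=O)/C(CCO[Si](C)(C)C(C)(C)C)=C\[C@H](O[Si](C)(C)C(C)(C)C)C/C(C)=C/C=C(/C(C)C)C[C@@H](O[Si](C)(C)C)/C(C(=O)OC)=C/I | intermediate
24 | dimethyl (2Z,4R,6E,8E,11R,12Z)-4-[(tert-butyldimethylsilyl)oxy]-2-{2-[(tert-butyldimethylsilyl)oxy]ethyl}-11-hydroxy-12-(iodomethylidene)-6-methyl-9-(propan-2-yl)trideca-2,6,8-trienedioate | COC(=O)/C(CCO[Si](C)(C)C(C)(C)C)=C\[C@H](O[Si](C)(C)C(C)(C)C)C/C(C)=C/C=C(/C(C)C)C[C@@H](O)/C(C(=O)OC)=C/I | intermediate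
25 | dimethyl (2Z,4R,6E,8E,11R,12Z)-4,11-bis[(tert-butyldimethylsilyl)oxy]-2-{2-[(tert-butyldimethylsilyl)oxy]ethyl}-12-(iodomethylidene)-6-methyl-9-(propan-2-yl)trideca-2,6,8-trienedioate | COC(=O)/C(CCO[Si](C)(C)C(C)(C)C)=C\[C@H](O[Si](C)(C)C(C)(C)C)C/C(C)=C/C=C(/C(C)C)C[C@@H](O[Si](C)(C)C(C)(C)C)/C(C(=O)OC)=C/I | intermediate
26 | dimethyl (2Z,4R,6E,8E,11R,12Z)-4,11-bis[(tert-butyldimethylsilyl)oxy]-2-(2-hydroxyethyl)-12-(iodomethylidene)-6-methyl-9-(propan-2-yl)trideca-2,6,8-trienedioate | COC(=O)/C(CCO)=C\[C@H](O[Si](C)(C)C(C)(C)C)C/C(C)=C/C=C(/C(C)C)C[C@@H](O[Si](C)(C)C(C)(C)C)/C(C(=O)OC)=C/I | intermediate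
27 | dimethyl (2Z,4R,6E,8E,11R,12Z)-4,11-bis[(tert-butyldimethylsilyl)oxy]-2-(2-iodoethyl)-12-(iodomethylidene)-6-methyl-9-(propan-2-yl)trideca-2,6,8-trienedioate (seco diiodide) | ICC/C(C(=O)OC)=C/[C@H](O[Si](C)(C)C(C)(C)C)C/C(C)=C/C=C(/C(C)C)C[C@@H](O[Si](C)(C)C(C)(C)C)/C(C(=O)OC)=C/I | intermediate
28 | dimethyl (1Z,3R,5E,7E,10R,11Z)-3,10-bis[(tert-butyldimethylsilyl)oxy]-5-methyl-8-(propan-2-yl)cyclotetradeca-1,5,7,11-tetraene-1,11-dicarboxylate | COC(=O)/C1=C\[C@H](O[Si](C)(C)C(C)(C)C)C/C(C)=C/C=C(/C(C)C)C[C@@H](O[Si](C)(C)C(C)(C)C)/C(C(=O)OC)=C/CC1 | intermediate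
29 | dimethyl (1Z,3R,5E,7E,10R,11Z)-3,10-dihydroxy-5-methyl-8-(propan-2-yl)cyclotetradeca-1,5,7,11-tetraene-1,11-dicarboxylate | COC(=O)/C1=C\[C@H](O)C/C(C)=C/C=C(/C(C)C)C[C@@H](O)/C(C(=O)OC)=C/CC1 | intermediate
30 | dimethyl (1Z,3R,5E,7E,10R,11Z)-3,10-diacetoxy-5-methyl-8-(propan-2-yl)cyclotetradeca-1,5,7,11-tetraene-1,11-dicarboxylate | COC(=O)/C1=C\[C@H](OC(C)=O)C/C(C)=C/C=C(/C(C)C)C[C@@H](OC(C)=O)/C(C(=O)OC)=C/CC1 | intermediate
31 | dimethyl (1Z,3R,5S,6S,7E,10R,11Z)-3,10-diacetoxy-5,6-epoxy-5-methyl-8-(propan-2-yl)cyclotetradeca-1,7,11-triene-1,11-dicarboxylate (CNP0359666.2) | COC(=O)/C1=C\[C@H](OC(C)=O)C[C@]2(C)O[C@H]2/C=C(/C(C)C)C[C@@H](OC(C)=O)/C(C(=O)OC)=C/CC1 | target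

Total step count: 19. Longest linear sequence: 15 steps (steps 1 to 5, 7 and 11 to 19).

Steps most likely to fail

Step 17. Intermolecular coupling may outrun ring closure, either C–I bond may be reduced to C–H before the coupling, and the alkenylnickel may lose its geometry. The fallback sets out from 27 and returns at 28, and it replaces the radical cross-electrophile process by a polar two-stage coupling. Iodine–magnesium exchange with i-PrMgCl·LiCl in THF at −40 °C would take place only at the activated alkenyl iodide, with retention and with the primary iodide left alone. Transmetalation with ZnCl2 would give the C12 alkenylzinc chloride F1. Slow addition of F1 to Pd2(dibenzylideneacetone)3, P(c-C5H9)3 and N-methylimidazole in THF/NMP at 60 °C would then close the ring by intramolecular alkyl–alkenyl Negishi coupling at the primary iodide.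

Step 13. The skipped dienal may isomerise into conjugation before the C–C bond forms, and facial discrimination at C10 may be insufficient. The fallback sets out from 20 and returns at 24, and it separates bond formation from stereocontrol. The union with 21 would be run with MgI2 in CH2Cl2 at 0 °C, an achiral iodo-aldol that should give 24 together with its C10 epimer, the 11S alcohol F2. Acylation of the mixture with vinyl acetate and Burkholderia cepacia lipase would then differentiate the two. By the empirical size rule for secondary alcohols, with the branched alkenyl ester unit as the large group, the 11R carbinol should be esterified to the 11R acetate F3 while F2 stays behind. After chromatographic separation, the same lipase in phosphate buffer would hydrolyse F3 to 24.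

Step 19. The dioxirane may fail to discriminate C5=C6 from C7=C8, a second epoxidation may follow, and the face may be mismatched with the ring conformation. The fallback sets out from 28 and returns at 31, and it replaces steric discrimination by hydroxyl-directed oxygen delivery.
- Partial desilylation (HF·pyridine, pyridine, THF, 0 °C, stopped early) would free the less hindered C3 oxygen and give the C3 alcohol F4.
- A vanadium-catalysed homoallylic epoxidation would deliver oxygen from the C3 hydroxyl to C5=C6 only and give the epoxy alcohol F5. The conditions are VO(O-i-Pr)3, a chiral bis-hydroxamic acid ligand of the antipode matched to the 5S,6S face, cumene hydroperoxide, toluene, 0 °C.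
- Acetylation (Ac2O, 4-(dimethylamino)pyridine, pyridine) would give the C3 acetate F6.
- Bu4NF buffered with AcOH in THF would remove the C10 silyl ether and give the C10 alcohol F7, and a second acetylation would give 31.

Further compounds
F1 | step 17 | C12 alkenylzinc chloride derived from 27 (C13 iodide retained) | ICC/C(C(=O)OC)=C/[C@H](O[Si](C)(C)C(C)(C)C)C/C(C)=C/C=C(/C(C)C)C[C@@H](O[Si](C)(C)C(C)(C)C)/C(C(=O)OC)=C/[Zn]Cl
F2 | step 13 | dimethyl (2Z,4R,6E,8E,11S,12Z)-4-[(tert-butyldimethylsilyl)oxy]-2-{2-[(tert-butyldimethylsilyl)oxy]ethyl}-11-hydroxy-12-(iodomethylidene)-6-methyl-9-(propan-2-yl)trideca-2,6,8-trienedioate | COC(=O)/C(CCO[Si](C)(C)C(C)(C)C)=C\[C@H](O[Si](C)(C)C(C)(C)C)C/C(C)=C/C=C(/C(C)C)C[C@H](O)/C(C(=O)OC)=C/I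
F3 | step 13 | dimethyl (2Z,4R,6E,8E,11R,12Z)-11-acetoxy-4-[(tert-butyldimethylsilyl)oxy]-2-{2-[(tert-butyldimethylsilyl)oxy]ethyl}-12-(iodomethylidene)-6-methyl-9-(propan-2-yl)trideca-2,6,8-trienedioate | COC(=O)/C(CCO[Si](C)(C)C(C)(C)C)=C\[C@H](O[Si](C)(C)C(C)(C)C)C/C(C)=C/C=C(/C(C)C)C[C@@H](OC(C)=O)/C(C(=O)OC)=C/I
F4 | step 19 | dimethyl (1Z,3R,5E,7E,10R,11Z)-10-[(tert-butyldimethylsilyl)oxy]-3-hydroxy-5-methyl-8-(propan-2-yl)cyclotetradeca-1,5,7,11-tetraene-1,11-dicarboxylate | COC(=O)/C1=C\[C@H](O)C/C(C)=C/C=C(/C(C)C)C[C@@H](O[Si](C)(C)C(C)(C)C)/C(C(=O)OC)=C/CC1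
F5 | step 19 | dimethyl (1Z,3R,5S,6S,7E,10R,11Z)-10-[(tert-butyldimethylsilyl)oxy]-5,6-epoxy-3-hydroxy-5-methyl-8-(propan-2-yl)cyclotetradeca-1,7,11-triene-1,11-dicarboxylate | COC(=O)/C1=C\[C@H](O)C[C@]2(C)O[C@H]2/C=C(/C(C)C)C[C@@H](O[Si](C)(C)C(C)(C)C)/C(C(=O)OC)=C/CC1
F6 | step 19 | dimethyl (1Z,3R,5S,6S,7E,10R,11Z)-3-acetoxy-10-[(tert-butyldimethylsilyl)oxy]-5,6-epoxy-5-methyl-8-(propan-2-yl)cyclotetradeca-1,7,11-triene-1,11-dicarboxylate | COC(=O)/C1=C\[C@H](OC(C)=O)C[C@]2(C)O[C@H]2/C=C(/C(C)C)C[C@@H](O[Si](C)(C)C(C)(C)C)/C(C(=O)OC)=C/CC1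
F7 | step 19 | dimethyl (1Z,3R,5S,6S,7E,10R,11Z)-3-acetoxy-5,6-epoxy-10-hydroxy-5-methyl-8-(propan-2-yl)cyclotetradeca-1,7,11-triene-1,11-dicarboxylate | COC(=O)/C1=C\[C@H](OC(C)=O)C[C@]2(C)O[C@H]2/C=C(/C(C)C)C[C@@H](O)/C(C(=O)OC)=C/CC1
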